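The readings were generated by integration from invented constants.

Treat the target in the flask as a level fed by the decay of starting material and drained by its own loss. The peak time then hangs on two lifetimes, that of starting material and that of target, while the share f of consumed starting material that becomes target scales the height and leaves the time alone.

| flask | starting material | first nucleophile | second nucleophile | remark | time |
|---|---|---|---|---|---|
| cedar | 0.50 M | 0.90 equiv | 1 equiv | run made earlier |  |
| maple | 0.75 M | 0.90 equiv | 1 equiv | run made earlier |  |
| flask | 1.0 M | 0.900 equiv | 1.00 equiv |  | 15 d |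

| run | time / d | target / % | starting material / % |
|---|---|---|---|
| cedar | 0.250 | 7.0 | 61.3 |
| cedar | 0.417 | 8.3 | 42.6 |
| cedar | 0.833 | 13.2 | 18.2 |
| cedar | 1.67 | 13.5 | 3.9 |
| cedar | 3.00 | 9.0 | 0 |
| cedar | 6.00 | 3.0 | 1.2 |
| cedar | 12.0 | 1.0 | 0.9 |
| maple | 0.250 | 10.2 | 57.5 |
| maple | 0.417 | 11.1 | 42.2 |
| maple | 0.833 | 16.3 | 18.8 |
| maple | 1.67 | 14.0 | 2.2 |
| maple | 3.00 | 9.8 | 0.2 |
| maple | 6.00 | 4.9 | 1.1 |
| maple | 12.0 | 1.2 | 0 |

(standard deviation of a reading: 1 percentage point)



- when, up to 15 d, the flask holds most target
- the amount of target, in percent of the starting material charged, at that time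
- the first time at which target reaches 7.9 %, in the same percent, in d

From 0.250 d to 0.833 d, averaged over the cedar and maple runs, starting material falls at

k_A = 2.00 d⁻¹

and from 1.67 d to 12.0 d, over the same runs, target falls at

k_0 = 0.245 d⁻¹

But those last readings lie near the scatter, so I cannot read a concentration dependence from them. My own reckoning therefore goes round once more: I suppose a pseudo-first-order loss on a partner charged in proportion to the starting material, and scale from the mean concentration of the two runs to the flask:

k_L = 0.392 d⁻¹

ρ = k_A/k_L = 5.10, the lifetime of target over that of starting material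

t* = ln ρ/(k_A − k_L) = 1.01 d

height = f·G, with G = ρ^(−1/(ρ−1)) = 0.672

The forecast gives 1.17 d, 18 % and 0.2 d on the ground that “The target later decays at about 0.25 /d, also concentration-independent”, so its peak comes later than mine.

The flask peaks at 0.930 d with 15.9 %, and reaches the asked level at 0.191 d.

    2 first nucleophile → homo dimer (k = 1.60 × 10⁻⁴ L mol⁻¹ min⁻¹)
    starting material → intermediate (k = 0.00140 min⁻¹)
    first nucleophile + intermediate → target (k = 0.0310 L mol⁻¹ min⁻¹)
    second nucleophile + target → over-reaction product (k = 4.70 × 10⁻⁴ L mol⁻¹ min⁻¹)
    intermediate → solvolysis product (k = 0.0320 min⁻¹)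
    second nucleophile + intermediate → other capture product (k = 0.0390 L mol⁻¹ min⁻¹)

At 0.344 d the flask makes target 4.02 times faster than it uses it up. With ρ = 5.10, dividing the peak by G gives f = 23.7 %, and the flask ends with 24.4 % as target plus over-reaction product. In the scheme target is lost with second nucleophile, so I scale ρ by that charge, and the neighbour charged with 0.400 equiv has ρ = 12.8. Its end holds 30.7 % as those two products, so the rule gives a peak of 24.7 %, and that neighbour flask's peak stands at 25.0 %.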